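Labdane numbering is used throughout. Across ring B the oxygenated carbon C6 and the side-chain carbon C9 stand 1,4 to each other. This is the pattern that a 2-silyloxydiene (C5=C6–C7=C8) leaves on adding to an acceptor alkene (C9=C10), and C1–C4 of ring A act as the tether. A single intramolecular Diels–Alder reaction under a chiral bis(oxazoline) complex of divalent copper therefore makes C5–C10 and C8–C9, closes rings A and B, and sets C5, C8, C9 and C10. The precursor is an acyclic (2E,8Z,10E)-trienoyl oxazolidinone with the silyl enol ether at C6. Afterwards the enol ether supplies the C7=C8 enone for both hydroxyls, and C11 is extended by vinylation and Suzuki coupling.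

Key step: step 8

Remark on the structure: the SMILES describes the (5R,6R,8S,9S,10R,13E) isomer, which belongs to the enantiomeric labdane series. It is a trans-decalin with C20, C17 and C11 on one face and H5, H9, 6-OH and 8-OH on the other. Both hydroxyls are equatorial.

Assumption: the sense of induction in step 8 is taken from the square-planar chelate model of enoyl oxazolidinones bound to the copper bis(oxazoline) dication, which calls for the (S,S)-ligand. If the trisubstituted dienophile responded in the opposite sense, the (R,R)-ligand would be used and nothing else would change.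

Step 1
Reactants: 1 2-(3-chloropropyl)-2-methyl-1,3-dioxolane (commercial ethylene ketal of 5-chloropentan-2-one); 2 mesityl oxide
Product: 5 4,4-dimethylnonane-2,8-dione, via Grignard reagent 3 (not isolated), via silyl enol ether 4 (not isolated)
Conditions: Mg, THF, reflux; then CuBr·SMe2 (10 mol %), TMSCl, 2, THF, −78 → 0 °C; then 1 M HCl, THF, rt
Reagents that add atoms: water O (carbonyl oxygen at C10 after ketal hydrolysis); magnesium [Mg] (only in 3); chlorotrimethylsilane C[Si](C)(C)Cl (only in 4)
Why: Copper-catalysed, TMSCl-accelerated conjugate addition of a primary Grignard reagent to the β,β-disubstituted enone builds the quaternary carbon C4, and the acidic work-up hydrolyses the silyl enol ether and the dioxolane in the same operation.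

Step 2
Reactants: 5 4,4-dimethylnonane-2,8-dione; 6 tert-butyl diethylphosphonoacetate
Product: 8 tert-butyl (2E)-3,7,7-trimethyl-9-oxodec-2-enoate, via sodium phosphonate 7 (not isolated)
Conditions: NaH (1.0 equiv), 6 (1.05 equiv), THF, 0 °C; then 5, 0 °C → rt; chromatographic removal of the Z-isomer
Reagents that add atoms: sodium hydride [H-].[Na+] (sodium only in 7)
Why: Horner–Wadsworth–Emmons olefination with one equivalent of the bulky anion should take the open C10 methyl ketone, since the C6 carbonyl is retarded by its neopentyl-type CH2–C(CH3)2 neighbour; the E-alkene is the normal major isomer from methyl ketones, and running the step before any enone exists means the anion meets no Michael acceptor.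

Step 3
Reactants: 8 tert-butyl (2E)-3,7,7-trimethyl-9-oxodec-2-enoate; 9 acetaldehyde
Product: 11 tert-butyl (2E)-11-hydroxy-3,7,7-trimethyl-9-oxododec-2-enoate (carbinol centre unassigned), via boron enolate 10 (not isolated)
Conditions: Cy2BCl, Et3N, Et2O, −78 → 0 °C; 9, −78 °C; then MeOH, pH 7 buffer, H2O2, 0 °C
Reagents that add atoms: chlorodicyclohexylborane ClB(C1CCCCC1)C1CCCCC1 (only in 10)
Why: Boron-mediated aldol addition, in which Cy2BCl/Et3N enolises ketones but not esters (so the 2E-enoate is not touched) and for steric reasons deprotonates the C7 methyl group and not the neopentyl C5 methylene; the new carbinol centre disappears in step 4.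

Step 4
Reactants: 11 tert-butyl (2E)-11-hydroxy-3,7,7-trimethyl-9-oxododec-2-enoate
Product: 13 tert-butyl (2E,10E)-3,7,7-trimethyl-9-oxododeca-2,10-dienoate, via mesylate 12 (not isolated)
Conditions: MsCl, Et3N, CH2Cl2, 0 °C; then DBU, rt
Reagents that add atoms: methanesulfonyl chloride CS(=O)(=O)Cl (only in 12)
Why: Mesylation followed by E1cB elimination gives the conjugated propenyl ketone in its thermodynamically preferred E geometry.

Step 5
Reactants: 13 tert-butyl (2E,10E)-3,7,7-trimethyl-9-oxododeca-2,10-dienoate
Product: 14 (2E,10E)-3,7,7-trimethyl-9-oxododeca-2,10-dienoic acid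
Conditions: TFA–CH2Cl2 (1:4), 0 °C → rt
Reagents that add atoms: none
Why: Acidolysis of the tert-butyl ester (loss of isobutene) frees the acid without the aqueous base that a hindered alkyl enoate would need and that would hydrate or cleave the propenyl ketone.

Step 6
Reactants: 14 (2E,10E)-3,7,7-trimethyl-9-oxododeca-2,10-dienoic acid; 15 oxazolidin-2-one
Product: 17 3-[(2E,10E)-3,7,7-trimethyl-9-oxododeca-2,10-dienoyl]oxazolidin-2-one, via mixed anhydride 16 (not isolated)
Conditions: PivCl, Et3N, THF, −20 °C; then LiCl, 15, −20 °C → rt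
Reagents that add atoms: pivaloyl chloride CC(C)(C)C(=O)Cl (only in 16)
Why: N-Acylation of the oxazolidinone through the mixed pivalic anhydride with LiCl/Et3N activation is a standard imide synthesis that is mild enough for the enone, and the low temperature suppresses deconjugation through a vinylketene so that the 2E geometry is kept.

Step 7
Reactants: 17 3-[(2E,10E)-3,7,7-trimethyl-9-oxododeca-2,10-dienoyl]oxazolidin-2-one
Product: 18 3-[(2E,8Z,10E)-9-(tert-butyldimethylsilyloxy)-3,7,7-trimethyldodeca-2,8,10-trienoyl]oxazolidin-2-one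
Conditions: TBSOTf (1.2 equiv), Et3N (2 equiv), CH2Cl2, −78 → 0 °C; cold NaHCO3 work-up, Et3N-deactivated silica
Reagents that add atoms: tert-butyldimethylsilyl triflate CC(C)(C)[Si](C)(C)OS(=O)(=O)C(F)(F)F
Why: Soft enolisation, in which the more Lewis-basic enone oxygen is silylated and Et3N removes an α′-proton from C5 to give the cross-conjugated 2-silyloxydiene usual for alkyl propenyl ketones; the bulky C4 group ends up trans to the vinyl substituent (8Z) to avoid allylic strain, and the much less basic imide is left alone.

Step 8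
Reactants: 18 3-[(2E,8Z,10E)-9-(tert-butyldimethylsilyloxy)-3,7,7-trimethyldodeca-2,8,10-trienoyl]oxazolidin-2-one
Product: 19 3-{[(1R,2R,4aR,8aR)-4-(tert-butyldimethylsilyloxy)-2,5,5,8a-tetramethyl-1,2,4a,5,6,7,8,8a-octahydronaphthalen-1-yl]carbonyl}oxazolidin-2-one (labdane centres 5R,8R,9R,10R; trans-fused; C20, C11 and C17 on one face)
Conditions: [Cu((S,S)-t-Bu-box)](SbF6)2 (20 mol %; from CuCl2, AgSbF6 and 2,2'-isopropylidenebis[(4S)-4-tert-butyl-2-oxazoline]), CH2Cl2, 4 Å MS, 0 °C → rt
Reagents that add atoms: none
Why: The dicationic complex of divalent copper binds both imide carbonyls in a square-planar chelate and lowers the LUMO of the s-cis enoyl unit, so that the nucleophilic diene terminus C5 bonds to the β-carbon C10 and C8 bonds to C9, either in one asynchronous [4+2] event or as a Mukaiyama–Michael addition followed by a Michael ring closure, both paths ending in 19. The closest known reactions are the copper bis(oxazoline)-catalysed intramolecular Diels–Alder reactions of trienoyl oxazolidinones and Lewis-acid-catalysed cycloadditions of 2-silyloxydienes; the dienophile used here is β,β-disubstituted and thus more hindered than in those cases, which is why the risk of the route is placed in this step. Ring B closes as the new cyclohexene of the [4+2] union of C5–C8 with C9–C10, and ring A closes as the six-membered ring spanned by the four-atom tether C1–C4 (type 1 mode of a 1,7,9-decatriene). C10 and C9 are set in the absolute sense by the (S,S)-ligand, whose tert-butyl group shields one face of the chelated dienophile, and relative to each other by the 2E-alkene (C20 cis to C11); C5 follows from the 8Z-enol ether together with the endo transition state (imide carbonyl under the diene, tether exo), which gives the trans ring fusion, and C8 follows from the 10E-alkene in the same transition state. The step needs regio-, endo and facial selectivity: the tether enforces a regiochemistry that the donor–acceptor polarity also prefers, the gem-dimethyl group at C4 favours the folded conformer, and the β-methyl group C20 destabilises the s-trans enoyl rotamer so that the facial model applies. C8 becomes sp2 again in step 10 and C5 and C9 hold their thermodynamically preferred configurations next to later carbonyl groups, so only C10 has to be delivered correctly here.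

Step 9
Reactants: 19 cycloadduct imide
Product: 20 [4-(tert-butyldimethylsilyloxy)-2,5,5,8a-tetramethyl-1,2,4a,5,6,7,8,8a-octahydronaphthalen-1-yl]methanol (C11 alcohol; labdane centres 5R,8S,9R,10S, same spatial arrangement as 19)
Conditions: LiBH4, MeOH (1 equiv), Et2O–THF, 0 °C
Reagents that add atoms: none
Why: Reductive cleavage of the N-acyl oxazolidinone, in which lithium-activated borohydride attacks the exocyclic, twisted acyl carbonyl and takes it to the primary alcohol while the silyl enol ether and all stereocentres stay untouched.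

Step 10
Reactants: 20 C11 alcohol with C6 silyl enol ether
Product: 21 4-(hydroxymethyl)-3,4a,8,8-tetramethyl-4a,5,6,7,8,8a-hexahydronaphthalen-1(4H)-one (C6 ketone, C7=C8 alkene, C11 alcohol; 5R,9R,10S)
Conditions: Pd(OAc)2 (1.1 equiv), MeCN, rt
Reagents that add atoms: none
Why: Saegusa–Ito oxidation, in which palladation of the enol ether at C7 and syn β-hydride elimination of H8, which lies on the open face, place the enone exactly where the enol ether dictates; the C8 centre is erased on purpose.

Step 11
Reactants: 21 hydroxy enone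
Product: 22 7,8-epoxide of 21 with the oxygen anti to C20 (5R,7R,8R,9R,10S)
Conditions: 30 % H2O2 (excess), NaOH (cat.), MeOH, 0 °C → rt
Reagents that add atoms: hydrogen peroxide OO
Why: Weitz–Scheffer nucleophilic epoxidation, in which the hydroperoxide anion reaches C8 from the face opposite the axial C20 methyl group and the C9 substituent, setting the C8–O bond anti to C20 and pushing C17 syn to C20; in excess H2O2 the effective base is only the hydroperoxide anion, which spares the γ-proton at C9, the hydroxymethyl group and the more stable trans ring fusion.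

Step 12
Reactants: 22 epoxy ketone
Product: 24 4-(hydroxymethyl)-3,4a,8,8-tetramethyldecahydronaphthalene-1,3-diol (6,8,11-triol; 5R,6R,8S,9R,10R), via keto diol 23 (not isolated)
Conditions: SmI2 (2.5 equiv), THF–MeOH, −78 °C; then SmI2 (4 equiv), H2O, Et3N, 0 °C → rt
Reagents that add atoms: none
Why: Single-electron reduction, in which SmI2 first cleaves the C7–O bond α to the carbonyl with the C8–O bond and its configuration intact, and after activation by water and amine reduces the C6 ketone through ketyl and carbanion stages to the more stable equatorial alcohol, the outcome known from dissolving-metal reductions of ketones flanked by axial methyl groups, whereas hydride reagents would attack the open face and give the axial epimer.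

Step 13
Reactants: 24 6,8,11-triol
Product: 25 2,4-dihydroxy-2,5,5,8a-tetramethyldecahydronaphthalene-1-carbaldehyde (C11 aldehyde; 5R,6R,8S,9S,10R)
Conditions: TEMPO (10 mol %), PhI(OAc)2 (1.1 equiv), CH2Cl2, rt
Reagents that add atoms: none
Why: Oxoammonium (TEMPO) oxidation selects the primary alcohol on steric grounds, the C6 carbinol being shielded by the C4 methyl groups and the C8 alcohol being tertiary, and the nearly neutral medium avoids dehydration of the β-hydroxy aldehyde.

Step 14
Reactants: 25 dihydroxy aldehyde
Product: 26 4-ethenyl-3,4a,8,8-tetramethyldecahydronaphthalene-1,3-diol (C11=C12 vinyl diol; 5R,6R,8S,9S,10R)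
Conditions: Ph3PCH3Br (4 equiv), KHMDS (3.8 equiv), THF, 0 °C; then 25, −78 → 0 °C
Reagents that add atoms: methyltriphenylphosphonium bromide C[P+](c1ccccc1)(c1ccccc1)c1ccccc1.[Br-]
Why: Wittig methylenation, in which the small non-stabilised ylide, made with a slight deficit of base, adds to the aldehyde at low temperature much faster than it can remove the hindered axial proton at C9, so that elimination, retro-aldol cleavage and epimerisation are avoided (C11 is equatorial in any case).

Step 15
Reactants: 27 methyl but-2-ynoate
Product: 29 methyl (2E)-3-(tributylstannyl)but-2-enoate, via alkenylcopper 28 (not isolated)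
Conditions: Bu3SnH, LDA, THF, −78 → 0 °C; CuBr·SMe2, −78 °C; 27, MeOH, −78 °C
Reagents that add atoms: tributyltin hydride CCCC[SnH](CCCC)CCCC; CuBr·SMe2 [Cu]Br.CSC (copper only in 28)
Why: Stannylcupration, a syn addition of tin and copper across the ynoate whose kinetic adduct is protonated in situ at −78 °C, places tin trans to the ester (E), the geometry that direct hydroiodination of the ynoate would not give.

Step 16
Reactants: 29 methyl (2E)-3-(tributylstannyl)but-2-enoate
Product: 30 methyl (2E)-3-iodobut-2-enoate
Conditions: I2, CH2Cl2, 0 °C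
Reagents that add atoms: iodine [I][I]
Why: Iododestannylation is an electrophilic ipso substitution at the alkenyl carbon and proceeds with retention of the alkene geometry.

Step 17
Reactants: 26 vinyl diol; 30 methyl (2E)-3-iodobut-2-enoate
Product: 32 methyl (2E)-5-[(1S,2S,4R,4aR,8aR)-2,4-dihydroxy-2,5,5,8a-tetramethyldecahydronaphthalen-1-yl]-3-methylpent-2-enoate (target), via alkylborane 31 (not isolated)
Conditions: 9-BBN (excess), THF, 0 °C → rt; H2O; then 30, Pd(dppf)Cl2 (5 mol %), AsPh3, Cs2CO3, DMF, rt
Reagents that add atoms: 9-borabicyclo[3.3.1]nonane B1C2CCCC1CCC2 (only in 31)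
Why: Anti-Markovnikov hydroboration puts boron on the terminal carbon C12, and the B-alkyl Suzuki–Miyaura coupling forms C12–C13 with retention of the E geometry at room temperature, so that the methyl ester and both free hydroxyls survive (the extra 9-BBN taken up by the hydroxyls is released when water is added).

Compound list
1 | 2-(3-chloropropyl)-2-methyl-1,3-dioxolane | CC1(CCCCl)OCCO1 | starting material
2 | mesityl oxide (4-methylpent-3-en-2-one) | CC(=O)C=C(C)C | starting material
3 | [3-(2-methyl-1,3-dioxolan-2-yl)propyl]magnesium chloride | CC1(CCC[Mg]Cl)OCCO1 | intermediate (not isolated)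
4 | trimethyl{[4,4-dimethyl-7-(2-methyl-1,3-dioxolan-2-yl)hept-2-en-2-yl]oxy}silane (alkene geometry irrelevant) | CC(O[Si](C)(C)C)=CC(C)(C)CCCC1(C)OCCO1 | intermediate (not isolated)
5 | 4,4-dimethylnonane-2,8-dione | CC(=O)CC(C)(C)CCCC(C)=O | intermediate
6 | tert-butyl diethylphosphonoacetate | CCOP(=O)(CC(=O)OC(C)(C)C)OCC | starting material
7 | sodium salt of 6 | CCOP(=O)([CH-]C(=O)OC(C)(C)C)OCC.[Na+] | intermediate (not isolated)
8 | tert-butyl (2E)-3,7,7-trimethyl-9-oxodec-2-enoate | CC(=O)CC(C)(C)CCC/C(C)=C/C(=O)OC(C)(C)C | intermediate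
9 | acetaldehyde | CC=O | starting material
10 | dicyclohexylboron enolate of 8 (C6–O–B, C6=C7) | C=C(OB(C1CCCCC1)C1CCCCC1)CC(C)(C)CCC/C(C)=C/C(=O)OC(C)(C)C | intermediate (not isolated)
11 | tert-butyl (2E)-11-hydroxy-3,7,7-trimethyl-9-oxododec-2-enoate | CC(O)CC(=O)CC(C)(C)CCC/C(C)=C/C(=O)OC(C)(C)C | intermediate
12 | methanesulfonate of 11 | CC(OS(C)(=O)=O)CC(=O)CC(C)(C)CCC/C(C)=C/C(=O)OC(C)(C)C | intermediate (not isolated)
13 | tert-butyl (2E,10E)-3,7,7-trimethyl-9-oxododeca-2,10-dienoate | C/C=C/C(=O)CC(C)(C)CCC/C(C)=C/C(=O)OC(C)(C)C | intermediate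
14 | (2E,10E)-3,7,7-trimethyl-9-oxododeca-2,10-dienoic acid | C/C=C/C(=O)CC(C)(C)CCC/C(C)=C/C(=O)O | intermediate
15 | oxazolidin-2-one | O=C1NCCO1 | starting material
16 | mixed pivalic anhydride of 14 | C/C=C/C(=O)CC(C)(C)CCC/C(C)=C/C(=O)OC(=O)C(C)(C)C | intermediate (not isolated)
17 | 3-[(2E,10E)-3,7,7-trimethyl-9-oxododeca-2,10-dienoyl]oxazolidin-2-one | C/C=C/C(=O)CC(C)(C)CCC/C(C)=C/C(=O)N1CCOC1=O | intermediate
18 | 3-[(2E,8Z,10E)-9-(tert-butyldimethylsilyloxy)-3,7,7-trimethyldodeca-2,8,10-trienoyl]oxazolidin-2-one | O=C(N1CCOC1=O)/C=C(\C)CCCC(C)(C)/C=C(O[Si](C)(C)C(C)(C)C)/C=C/C | intermediate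
19 | trans-fused decalin silyl enol ether with the C11 imide (5R,8R,9R,10R) | O=C(N3CCOC3=O)[C@H]1[C@]2(C)CCCC(C)(C)[C@H]2C(O[Si](C)(C)C(C)(C)C)=C[C@H]1C | intermediate
20 | C11 alcohol with C6 silyl enol ether (5R,8S,9R,10S) | OC[C@H]1[C@]2(C)CCCC(C)(C)[C@H]2C(O[Si](C)(C)C(C)(C)C)=C[C@H]1C | intermediate
21 | 11-hydroxy 7-en-6-one (5R,9R,10S) | OC[C@H]1[C@]2(C)CCCC(C)(C)[C@H]2C(=O)C=C1C | intermediate
22 | 11-hydroxy 7,8-epoxy 6-ketone, oxygen anti to C20 (5R,7R,8R,9R,10S) | OC[C@H]1[C@]2(C)CCCC(C)(C)[C@H]2C(=O)[C@@H]3O[C@]13C | intermediate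
23 | 8,11-dihydroxy 6-ketone (5R,8S,9R,10S) | OC[C@H]1[C@]2(C)CCCC(C)(C)[C@H]2C(=O)C[C@]1(C)O | intermediate (not isolated)
24 | 6,8,11-triol (5R,6R,8S,9R,10R) | OC[C@H]1[C@]2(C)CCCC(C)(C)[C@H]2[C@H](O)C[C@]1(C)O | intermediate
25 | 6,8-dihydroxy 11-aldehyde (5R,6R,8S,9S,10R) | O=C[C@H]1[C@]2(C)CCCC(C)(C)[C@H]2[C@H](O)C[C@]1(C)O | intermediate
26 | C11=C12 vinyl 6,8-diol (5R,6R,8S,9S,10R) | C=C[C@H]1[C@]2(C)CCCC(C)(C)[C@H]2[C@H](O)C[C@]1(C)O | intermediate
27 | methyl but-2-ynoate | CC#CC(=O)OC | starting material
28 | methyl 2-cuprio-3-(tributylstannyl)but-2-enoate (tin and copper cis) | COC(=O)/C([Cu])=C(\C)[Sn](CCCC)(CCCC)CCCC | intermediate (not isolated)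
29 | methyl (2E)-3-(tributylstannyl)but-2-enoate | COC(=O)/C=C(\C)[Sn](CCCC)(CCCC)CCCC | intermediate
30 | methyl (2E)-3-iodobut-2-enoate | COC(=O)/C=C(\C)I | intermediate
31 | C12 B-alkyl-9-BBN adduct of 26 (drawn with free hydroxyls) | C1CC2CCCC(C1)B2CC[C@H]3[C@]4(C)CCCC(C)(C)[C@H]4[C@H](O)C[C@]3(C)O | intermediate (not isolated)
32 | methyl (2E)-5-[(1S,2S,4R,4aR,8aR)-2,4-dihydroxy-2,5,5,8a-tetramethyldecahydronaphthalen-1-yl]-3-methylpent-2-enoate | COC(=O)/C=C(\C)CC[C@H]1[C@]2(C)CCCC(C)(C)[C@H]2[C@H](O)C[C@]1(C)O | target

Total step count: 17. Longest linear sequence: 15 (steps 1–14 and 17). Steps 15 and 16 form a two-step branch.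

Steps most likely to fail

1. Step 8.
- What may go wrong:
  - The cycloaddition may be too slow, because the C5–C10 bond joins a neopentyl diene terminus to a fully substituted β-carbon.
  - Adventitious acid may strip the silyl group from the diene.
  - The reaction may stop after the first C–C bond.
  - Facial or endo selectivity may erode.
- Fallback: auxiliary control with a stoichiometric, stronger Lewis acid in place of catalyst control. It sets out from acid 14. The mixed anhydride 16 is treated with lithiated (R)-4-benzyloxazolidin-2-one to give (4R)-4-benzyl-3-[(2E,10E)-3,7,7-trimethyl-9-oxododeca-2,10-dienoyl]oxazolidin-2-one F1. TBSOTf/Et3N, as in step 7, gives its (8Z)-silyl dienol ether F2. Me2AlCl (1.4 equiv, CH2Cl2, −30 °C → rt) forms a cationic aluminium chelate in which the benzyl group covers the same dienophile face that the ligand covers in step 8. The auxiliary-controlled intramolecular Diels–Alder reaction then gives the 4-benzyl analogue of the cycloadduct F3. LiBH4, as in step 9, removes the auxiliary, and the route is rejoined at alcohol 20.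

2. Step 7.
- What may go wrong:
  - Proton loss may occur from C17 (γ) instead of the hindered C5.
  - The imide may be partly enolised and silylated.
  - A mixture of enol ether geometries may form.
- Fallback: the silyl dienol ether is made before any imide is present, so that a kinetic amide base can be used. It sets out from mesityl oxide 2. Hosomi–Sakurai allylation (allyltrimethylsilane, TiCl4, CH2Cl2, −78 °C) gives 4,4-dimethylhept-6-en-2-one F4. LDA and then acetaldehyde 9 give 2-hydroxy-6,6-dimethylnon-8-en-4-one F5, which is dehydrated (TsOH cat., toluene, heat) to (2E)-6,6-dimethylnona-2,8-dien-4-one F6. LDA, TBSCl, THF–DMPU at −78 °C removes the α′-proton under kinetic control and gives tert-butyl{[(2E,4Z)-6,6-dimethylnona-2,4,8-trien-4-yl]oxy}dimethylsilane F7. 9-BBN adds only to the terminal alkene to give the B-alkyl borane F8. In parallel, iodide 30 is hydrolysed (LiOH, THF–H2O, 0 °C) to (2E)-3-iodobut-2-enoic acid F9, which acylates 15 (PivCl, Et3N, LiCl) to give 3-[(2E)-3-iodobut-2-enoyl]oxazolidin-2-one F10. A B-alkyl Suzuki–Miyaura coupling of the two (Pd(dppf)Cl2, K3PO4, DMF, rt) comes back to the route at 18. This path also fixes the 2E geometry by retention and bypasses steps 1–7.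

3. Step 9.
- What may go wrong: hydride may attack the unhindered ring carbonyl of the oxazolidinone instead of the crowded exocyclic one. This opens the ring and leaves an unreactive amide.
- Fallback: hydrolysis followed by reduction in place of direct reductive cleavage. It sets out from 19. LiOH/H2O2 (THF–H2O, 0 °C) is used because hydroperoxide cleaves N-acyl oxazolidinones at the exocyclic carbonyl even when that carbonyl is the more hindered one. It gives the C11 carboxylic acid F11, which LiAlH4 (Et2O, 0 °C) reduces to alcohol 20, where the route is rejoined.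

Further compounds
F1 | step 8 | (4R)-4-benzyl-3-[(2E,10E)-3,7,7-trimethyl-9-oxododeca-2,10-dienoyl]oxazolidin-2-one | C/C=C/C(=O)CC(C)(C)CCC/C(C)=C/C(=O)N1[C@H](Cc2ccccc2)COC1=O
F2 | step 8 | (4R)-4-benzyl-3-[(2E,8Z,10E)-9-(tert-butyldimethylsilyloxy)-3,7,7-trimethyldodeca-2,8,10-trienoyl]oxazolidin-2-one | O=C(N1[C@H](Cc2ccccc2)COC1=O)/C=C(\C)CCCC(C)(C)/C=C(O[Si](C)(C)C(C)(C)C)/C=C/C
F3 | step 8 | (4R)-4-benzyl analogue of cycloadduct 19 | O=C(N3[C@H](Cc4ccccc4)COC3=O)[C@H]1[C@]2(C)CCCC(C)(C)[C@H]2C(O[Si](C)(C)C(C)(C)C)=C[C@H]1C
F4 | step 7 | 4,4-dimethylhept-6-en-2-one | CC(=O)CC(C)(C)CC=C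
F5 | step 7 | 2-hydroxy-6,6-dimethylnon-8-en-4-one | CC(O)CC(=O)CC(C)(C)CC=C
F6 | step 7 | (2E)-6,6-dimethylnona-2,8-dien-4-one | C/C=C/C(=O)CC(C)(C)CC=C
F7 | step 7 | tert-butyl{[(2E,4Z)-6,6-dimethylnona-2,4,8-trien-4-yl]oxy}dimethylsilane | C=CCC(C)(C)/C=C(O[Si](C)(C)C(C)(C)C)/C=C/C
F8 | step 7 | B-alkyl-9-BBN adduct of F7 | C1CC2CCCC(C1)B2CCCC(C)(C)/C=C(O[Si](C)(C)C(C)(C)C)/C=C/C
F9 | step 7 | (2E)-3-iodobut-2-enoic acid | OC(=O)/C=C(\C)I
F10 | step 7 | 3-[(2E)-3-iodobut-2-enoyl]oxazolidin-2-one | O=C(N1CCOC1=O)/C=C(\C)I
F11 | step 9 | C11 carboxylic acid with C6 silyl enol ether (configuration as in 19) | OC(=O)[C@H]1[C@]2(C)CCCC(C)(C)[C@H]2C(O[Si](C)(C)C(C)(C)C)=C[C@H]1C
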